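The cyclohexene ring is cut into two three-carbon halves, C(OAr)–CH=C(CH3) and CH(OH)–CH2–CH(side chain). Its cis-1,4-dioxygen pattern across the C=C(CH3) unit marks it as a masked 2-methyl-5-alkylcyclohexa-1,3-diene, hence a carvone-type enone. One pot builds that enone: an amine-catalysed Michael/aldol-condensation/decarboxylation [3+3] of tert-butyl 3-oxopentanoate with a γ-methyl enal. The enal is cut from (R)-citronellic acid, used in reversed orientation (its carboxyl carbon becomes the side-chain ketone). The catalyst sets the ring carbon bearing the side chain. That centre relays both C–O centres through anti epoxidation of the diene and Pd-catalysed cis-1,4 opening by vanillin. A Pabon condensation finishes the curcuminoid.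

Key step: step 4

Remark on the chemistry: the 1,3-diketone of the target is drawn as one enol tautomer. The enol forms interconvert freely, so the last step delivers the equilibrium mixture that this drawing represents.

Step 1
Reactants: 1 (R)-citronellic acid
Product: 3 (3R)-N-methoxy-N,3,7-trimethyloct-6-enamide, via (3R)-1-(imidazol-1-yl)-3,7-dimethyloct-6-en-1-one 2 (not isolated)
Conditions: CDI, CH2Cl2, rt; then MeNHOMe·HCl, rt
Reagents that add atoms: N,O-dimethylhydroxylamine hydrochloride, CNOC.Cl
Why: Weinreb amide formation through the acyl imidazolide touches neither the alkene nor the β-stereocentre and stores the carboxyl carbon as a latent ketone that tolerates the acid, base and Pd conditions of steps 2–6.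

Step 2
Reactants: 3 (3R)-N-methoxy-N,3,7-trimethyloct-6-enamide
Product: 5 (3R)-N-methoxy-N,3-dimethyl-6-oxohexanamide, via (3R)-5-(5,5-dimethyl-1,2,4-trioxolan-3-yl)-N-methoxy-N,3-dimethylpentanamide 4 (not isolated)
Conditions: O3, CH2Cl2, −78 °C; then Me2S, −78 °C → rt
Reagents that add atoms: ozone, [O-][O+]=O
Why: Ozonolysis with reductive work-up cleaves the only C=C bond, sheds the isopropylidene carbons and leaves an aldehyde three carbons away from the untouched stereocentre.

Step 3
Reactants: 5 (3R)-N-methoxy-N,3-dimethyl-6-oxohexanamide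
Product: 6 (3S,4E)-N-methoxy-N,3-dimethyl-6-oxohex-4-enamide
Conditions: IBX (1.5 equiv), DMSO–PhF, 65 °C
Reagents that add atoms: none
Why: IBX α,β-dehydrogenation of the aldehyde through its enol should give the conjugated E-enal because the amide is far less enolisable, and the stereocentre is not involved (its descriptor changes from R to S only through the CIP ranking).

Step 4
Reactants: 6 (3S,4E)-N-methoxy-N,3-dimethyl-6-oxohex-4-enamide; 7 tert-butyl 3-oxopentanoate
Product: 10 (3S)-N-methoxy-N-methyl-3-[(1S)-4-methyl-5-oxocyclohex-3-en-1-yl]butanamide, via tert-butyl (3R,4S)-6-[methoxy(methyl)amino]-4-methyl-6-oxo-3-(2-oxoethyl)-2-propanoylhexanoate 8 (not isolated), via tert-butyl (6R)-6-{(2S)-4-[methoxy(methyl)amino]-4-oxobutan-2-yl}-3-methyl-2-oxocyclohex-3-ene-1-carboxylate 9 (not isolated)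
Conditions: (R)-2-{bis[3,5-bis(trifluoromethyl)phenyl](trimethylsilyloxy)methyl}pyrrolidine (10 mol %), PhCO2H (10 mol %), 7 (1.5 equiv), toluene, rt; then p-TsOH·H2O (30 mol %), toluene, 80 °C
Reagents that add atoms: none
Why: The amine condenses with 6 to an E,s-trans iminium ion and C2 of 7 adds to its β-carbon (first ring bond, 8); acid then enolises the ethyl ketone toward its CH2, which closes onto the aldehyde (second ring bond), followed by dehydration to 9, loss of isobutene and decarboxylation. This is the known organocatalytic Michael/aldol-condensation/decarboxylation [3+3] route from β-keto esters and enals to 2,5-disubstituted cyclohex-2-enones. The one ring closes as a 6-(enolendo)-exo-trig aldol, since the other enol of the ketone could only form a four-membered ring. The only ring stereocentre that survives, the CH bearing the side chain, is set by the catalyst: the CAr2(OTMS) group of the R catalyst shields one face of the iminium ion, so the donor adds to the other face and gives the (1S) ring carbon of 10; the centres at the ester-bearing carbon and the carbinol are erased by decarboxylation and dehydration, and the side-chain CH(CH3) is carried over from 1. The step needs 1,4- over 1,2-addition, reaction at the doubly activated CH2 of 7, and retention of the γ-stereocentre. These are secured by iminium activation, by the pKa gap within 7, and by a fast concentrated Michael stage (excess 7, weak-acid cocatalyst) that should outrun γ-deprotonation to the dienamine; the Weinreb amide is inert to both stages.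

Step 5
Reactants: 10 (3S)-N-methoxy-N-methyl-3-[(1S)-4-methyl-5-oxocyclohex-3-en-1-yl]butanamide
Product: 12 (3R)-3-{(2S)-4-[methoxy(methyl)amino]-4-oxobutan-2-yl}-6-methylcyclohexa-1,5-dien-1-yl trifluoromethanesulfonate, via lithium (3R)-3-{(2S)-4-[methoxy(methyl)amino]-4-oxobutan-2-yl}-6-methylcyclohexa-1,5-dien-1-olate 11 (not isolated)
Conditions: LiHMDS (1.05 equiv), THF, −78 °C; then PhNTf2, −78 → 0 °C
Reagents that add atoms: N-phenylbis(trifluoromethanesulfonimide), O=S(=O)(N(c1ccccc1)S(=O)(=O)C(F)(F)F)C(F)(F)F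
Why: Kinetic α′-deprotonation of a 2-methylcyclohexenone (the behaviour of carvone) gives the cross-conjugated dienolate, which is O-triflated, the ketone being several pKa units more acidic than the amide and no stereocentre being touched.

Step 6
Reactants: 12 (3R)-3-{(2S)-4-[methoxy(methyl)amino]-4-oxobutan-2-yl}-6-methylcyclohexa-1,5-dien-1-yl trifluoromethanesulfonate
Product: 13 (3S)-N-methoxy-N-methyl-3-[(1R)-4-methylcyclohexa-2,4-dien-1-yl]butanamide
Conditions: Pd(OAc)2 (5 mol %), PPh3 (10 mol %), HCO2H, Et3N, DMF, 50 °C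
Reagents that add atoms: none
Why: Palladium-catalysed formate reduction of an alkenyl triflate (oxidative addition, formate decarboxylation, C–H reductive elimination) replaces OTf by H with both double bonds left in place, which gives the 2-methyl-5-alkylcyclohexa-1,3-diene regiospecifically.

Step 7
Reactants: 13 (3S)-N-methoxy-N-methyl-3-[(1R)-4-methylcyclohexa-2,4-dien-1-yl]butanamide
Product: 15 (6S)-2-methyl-6-[(1R)-4-methylcyclohexa-2,4-dien-1-yl]hept-2-en-4-one, via the bromomagnesium alkoxide of the tetrahedral adduct 14 (not isolated)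
Conditions: 2-methylprop-1-enylmagnesium bromide (1.5 equiv), THF, 0 °C; then aq NH4Cl
Reagents that add atoms: 2-methylprop-1-enylmagnesium bromide, CC(C)=C[Mg]Br
Why: In this Weinreb ketone synthesis the chelated tetrahedral adduct stops after one addition and collapses on quench to the β,β-dimethyl enone, and the diene and both stereocentres are inert to the Grignard reagent.

Step 8
Reactants: 15 (6S)-2-methyl-6-[(1R)-4-methylcyclohexa-2,4-dien-1-yl]hept-2-en-4-one
Product: 16 (6S)-2-methyl-6-[(1S,3R,6R)-6-methyl-7-oxabicyclo[4.1.0]hept-4-en-3-yl]hept-2-en-4-one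
Conditions: DMDO (1.0 equiv), acetone–CH2Cl2, −40 °C; used without purification
Reagents that add atoms: dimethyldioxirane, CC1(C)OO1
Why: Electrophilic epoxidation should pick the trisubstituted, most electron-rich end of the diene over the disubstituted end and the electron-poor enone, and should approach anti to the side chain on the ring (substrate control of both epoxide carbons), while neutral DMDO spares the acid-labile vinyl epoxide.

Step 9
Reactants: 16 (6S)-2-methyl-6-[(1S,3R,6R)-6-methyl-7-oxabicyclo[4.1.0]hept-4-en-3-yl]hept-2-en-4-one; 17 vanillin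
Product: 18 4-{[(1R,4S,6R)-4-hydroxy-3-methyl-6-[(2S)-6-methyl-4-oxohept-5-en-2-yl]cyclohex-2-en-1-yl]oxy}-3-methoxybenzaldehyde
Conditions: Pd2(dba)3·CHCl3 (2.5 mol %), PPh3 (15 mol %), THF, 0 °C → rt
Reagents that add atoms: none
Why: In this Tsuji–Trost opening of a cyclic vinyl epoxide, Pd(0) ionises the tertiary allylic C–O bond with inversion, the alkoxide deprotonates vanillin and the phenoxide attacks the distal secondary allyl terminus anti to Pd, so double inversion places OAr cis to OH and trans to the side chain while the carbinol keeps the epoxide configuration.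

Step 10
Reactants: 17 vanillin; 19 acetylacetone
Product: 20 (5E)-6-(4-hydroxy-3-methoxyphenyl)hex-5-ene-2,4-dione (feruloylacetone)
Conditions: 19 (3 equiv), B2O3, B(OnBu)3, nBuNH2 (cat.), EtOAc, 75 °C; then 1 M HCl, 50 °C
Reagents that add atoms: none
Why: In the Pabon condensation boron chelation of the 1,3-diketone blocks the central carbon, so a terminal methyl condenses with vanillin under amine catalysis to the E-enone, and excess acetylacetone limits the reaction to one side.

Step 11
Reactants: 18 4-{[(1R,4S,6R)-4-hydroxy-3-methyl-6-[(2S)-6-methyl-4-oxohept-5-en-2-yl]cyclohex-2-en-1-yl]oxy}-3-methoxybenzaldehyde; 20 feruloylacetone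
Product: 21 bisabolocurcumin ether
Conditions: B2O3, B(OnBu)3, nBuNH2 (cat.), EtOAc, 65 °C; then 0.1 M HCl, 35 °C
Reagents that add atoms: none
Why: In this second Pabon condensation the remaining methyl of the boron-chelated diketone condenses with the aryl aldehyde to the E-alkene, under conditions too mild to engage the hindered side-chain enone or to ionise the allylic aryl ether, and no stereocentre is touched.

Compound list
1 | (R)-citronellic acid, (3R)-3,7-dimethyloct-6-enoic acid | C[C@H](CCC=C(C)C)CC(=O)O | starting material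
2 | (3R)-1-(imidazol-1-yl)-3,7-dimethyloct-6-en-1-one | C[C@H](CCC=C(C)C)CC(=O)n1ccnc1 | intermediate
3 | (3R)-N-methoxy-N,3,7-trimethyloct-6-enamide | C[C@H](CCC=C(C)C)CC(=O)N(C)OC | intermediate
4 | (3R)-5-(5,5-dimethyl-1,2,4-trioxolan-3-yl)-N-methoxy-N,3-dimethylpentanamide (secondary ozonide) | C[C@H](CCC1OOC(C)(C)O1)CC(=O)N(C)OC | intermediate
5 | (3R)-N-methoxy-N,3-dimethyl-6-oxohexanamide | C[C@H](CCC=O)CC(=O)N(C)OC | intermediate
6 | (3S,4E)-N-methoxy-N,3-dimethyl-6-oxohex-4-enamide | C[C@H](/C=C/C=O)CC(=O)N(C)OC | intermediate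
7 | tert-butyl 3-oxopentanoate | CCC(=O)CC(=O)OC(C)(C)C | starting material
8 | tert-butyl (3R,4S)-6-[methoxy(methyl)amino]-4-methyl-6-oxo-3-(2-oxoethyl)-2-propanoylhexanoate (C2 epimers) | CCC(=O)C(C(=O)OC(C)(C)C)[C@H](CC=O)[C@@H](C)CC(=O)N(C)OC | intermediate
9 | tert-butyl (6R)-6-{(2S)-4-[methoxy(methyl)amino]-4-oxobutan-2-yl}-3-methyl-2-oxocyclohex-3-ene-1-carboxylate (C1 epimers) | CC1=CC[C@H]([C@@H](C)CC(=O)N(C)OC)C(C(=O)OC(C)(C)C)C1=O | intermediate
10 | (3S)-N-methoxy-N-methyl-3-[(1S)-4-methyl-5-oxocyclohex-3-en-1-yl]butanamide | CC1=CC[C@@H](CC1=O)[C@@H](C)CC(=O)N(C)OC | intermediate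
11 | lithium (3R)-3-{(2S)-4-[methoxy(methyl)amino]-4-oxobutan-2-yl}-6-methylcyclohexa-1,5-dien-1-olate | CC1=CC[C@@H](C=C1[O-])[C@@H](C)CC(=O)N(C)OC.[Li+] | intermediate
12 | (3R)-3-{(2S)-4-[methoxy(methyl)amino]-4-oxobutan-2-yl}-6-methylcyclohexa-1,5-dien-1-yl trifluoromethanesulfonate | CC1=CC[C@@H](C=C1OS(=O)(=O)C(F)(F)F)[C@@H](C)CC(=O)N(C)OC | intermediate
13 | (3S)-N-methoxy-N-methyl-3-[(1R)-4-methylcyclohexa-2,4-dien-1-yl]butanamide | CC1=CC[C@@H](C=C1)[C@@H](C)CC(=O)N(C)OC | intermediate
14 | bromomagnesium alkoxide of the tetrahedral adduct of 13 with the alkenyl Grignard reagent | CC1=CC[C@@H](C=C1)[C@@H](C)CC(O[Mg]Br)(C=C(C)C)N(C)OC | intermediate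
15 | (6S)-2-methyl-6-[(1R)-4-methylcyclohexa-2,4-dien-1-yl]hept-2-en-4-one | CC1=CC[C@@H](C=C1)[C@@H](C)CC(=O)C=C(C)C | intermediate
16 | (6S)-2-methyl-6-[(1S,3R,6R)-6-methyl-7-oxabicyclo[4.1.0]hept-4-en-3-yl]hept-2-en-4-one (epoxide anti to the side chain) | C[C@]12O[C@H]1C[C@@H](C=C2)[C@@H](C)CC(=O)C=C(C)C | intermediate
17 | vanillin, 4-hydroxy-3-methoxybenzaldehyde | COc1cc(C=O)ccc1O | starting material
18 | 4-{[(1R,4S,6R)-4-hydroxy-3-methyl-6-[(2S)-6-methyl-4-oxohept-5-en-2-yl]cyclohex-2-en-1-yl]oxy}-3-methoxybenzaldehyde | COc1cc(C=O)ccc1O[C@H]1C=C(C)[C@@H](O)C[C@@H]1[C@@H](C)CC(=O)C=C(C)C | intermediate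
19 | acetylacetone, pentane-2,4-dione | CC(=O)CC(C)=O | starting material
20 | (5E)-6-(4-hydroxy-3-methoxyphenyl)hex-5-ene-2,4-dione (feruloylacetone) | COc1cc(/C=C/C(=O)CC(C)=O)ccc1O | intermediate
21 | bisabolocurcumin ether | COc1cc(/C=C/C(=O)/C=C(O)/C=C/c2ccc(O[C@H]3C=C(C)[C@@H](O)C[C@@H]3[C@@H](C)CC(=O)C=C(C)C)c(OC)c2)ccc1O | target

Total step count: 11. Longest linear sequence: 10 (steps 1–9 and 11).

Steps most likely to fail

Step 4. Conjugate addition to the γ-branched iminium ion may be slow. γ-Deprotonation to the dienamine could then erode the side-chain stereocentre, and a catalyst/substrate mismatch could lower the facial selectivity. The fallback sets out from 6 and returns at 10, and it separates the two bond formations. A Mukaiyama–Michael addition of 2-(trimethylsilyloxy)but-1-ene to 6 is run at −20 °C under the 2,4-dinitrobenzoic acid salt of (2R,5R)-5-benzyl-2-tert-butyl-3-methylimidazolidin-4-one; the acidic medium and low temperature disfavour γ-deprotonation. This should give (3S,4S)-N-methoxy-N,3-dimethyl-6-oxo-4-(2-oxoethyl)octanamide F1. A separate acid-catalysed aldol condensation (p-TsOH, toluene) then closes F1 to 10.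

Step 8. The risks are poor facial selectivity on the flexible diene, competing attack at the disubstituted alkene, and isomerisation or aromatisation of the vinyl epoxide. The fallback sets out from 10 and returns at 16, and it installs the epoxide at the enone stage.
- Alkaline H2O2 should add anti to the ring substituent, as it does with carvone, to give (3S)-N-methoxy-N-methyl-3-[(1S,3S,6S)-6-methyl-5-oxo-7-oxabicyclo[4.1.0]heptan-3-yl]butanamide F2.
- NaBH4/CeCl3 reduces F2 to the epoxy alcohol (3S)-3-[(1S,3R)-5-hydroxy-6-methyl-7-oxabicyclo[4.1.0]heptan-3-yl]-N-methoxy-N-methylbutanamide F3, whose carbinol configuration is of no consequence.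
- Dehydration with Martin sulfurane can only proceed toward the ring CH2 and gives (3S)-N-methoxy-N-methyl-3-[(1S,3R,6R)-6-methyl-7-oxabicyclo[4.1.0]hept-4-en-3-yl]butanamide F4.
- 2-Methylprop-1-enyllithium at −78 °C converts the amide of F4 into the enone 16.

Step 9. The risks are attack at the tertiary allyl terminus, β-hydride elimination toward dienol or arene, and re-ionisation of the aryl ether with loss of regio- and stereochemical integrity. The fallback sets out from 15 and returns at 18. It makes the ether with oxygen as the nucleophile, so that both C–O centres come from one cycloaddition.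
- Singlet oxygen (TPP, hν, O2, CH2Cl2, −40 °C) adds [4+2] to the diene anti to the side chain and gives the endoperoxide (6S)-2-methyl-6-(5-methyl-2,3-dioxabicyclo[2.2.2]oct-5-en-7-yl)hept-2-en-4-one F5.
- Thiourea reduces F5 to (6S)-6-[(1R,2R,5S)-2,5-dihydroxy-4-methylcyclohex-3-en-1-yl]-2-methylhept-2-en-4-one F6.
- TBSCl/imidazole silylates the less hindered carbinol next to the ring CH2 and gives the mono-TBS ether F7.
- NaH and 4-fluoro-3-methoxybenzaldehyde in DMF arylate the remaining alkoxide by SNAr with retention to give the silylated aryl ether F8.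
- HF·pyridine releases 18 from F8.

Further compounds
F1 | step 4 | (3S,4S)-N-methoxy-N,3-dimethyl-6-oxo-4-(2-oxoethyl)octanamide | CCC(=O)C[C@H](CC=O)[C@@H](C)CC(=O)N(C)OC
F2 | step 8 | (3S)-N-methoxy-N-methyl-3-[(1S,3S,6S)-6-methyl-5-oxo-7-oxabicyclo[4.1.0]heptan-3-yl]butanamide | C[C@]12O[C@H]1C[C@@H](CC2=O)[C@@H](C)CC(=O)N(C)OC
F3 | step 8 | (3S)-3-[(1S,3R)-5-hydroxy-6-methyl-7-oxabicyclo[4.1.0]heptan-3-yl]-N-methoxy-N-methylbutanamide (carbinol epimers) | C[C@]12O[C@H]1C[C@@H](CC2O)[C@@H](C)CC(=O)N(C)OC
F4 | step 8 | (3S)-N-methoxy-N-methyl-3-[(1S,3R,6R)-6-methyl-7-oxabicyclo[4.1.0]hept-4-en-3-yl]butanamide | C[C@]12O[C@H]1C[C@@H](C=C2)[C@@H](C)CC(=O)N(C)OC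
F5 | step 9 | (6S)-2-methyl-6-(5-methyl-2,3-dioxabicyclo[2.2.2]oct-5-en-7-yl)hept-2-en-4-one, O–O bridge anti to the side chain | CC1=C[C@@H]2OO[C@H]1C[C@@H]2[C@@H](C)CC(=O)C=C(C)C
F6 | step 9 | (6S)-6-[(1R,2R,5S)-2,5-dihydroxy-4-methylcyclohex-3-en-1-yl]-2-methylhept-2-en-4-one | O[C@H]1C=C(C)[C@@H](O)C[C@@H]1[C@@H](C)CC(=O)C=C(C)C
F7 | step 9 | (6S)-6-[(1R,2R,5S)-5-(tert-butyldimethylsilyloxy)-2-hydroxy-4-methylcyclohex-3-en-1-yl]-2-methylhept-2-en-4-one | O[C@H]1C=C(C)[C@@H](O[Si](C)(C)C(C)(C)C)C[C@@H]1[C@@H](C)CC(=O)C=C(C)C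
F8 | step 9 | 4-{[(1R,4S,6R)-4-(tert-butyldimethylsilyloxy)-3-methyl-6-[(2S)-6-methyl-4-oxohept-5-en-2-yl]cyclohex-2-en-1-yl]oxy}-3-methoxybenzaldehyde | COc1cc(C=O)ccc1O[C@H]1C=C(C)[C@@H](O[Si](C)(C)C(C)(C)C)C[C@@H]1[C@@H](C)CC(=O)C=C(C)C
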